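**Retrosynthetic overview**
1. Octacosanolide has a single ring, the 29-membered lactone ring A (C1 carbonyl, C2–C27 methylenes, C28 the OCH2 carbon, one ring oxygen). Ring A is closed in the last step, directly at the saturated oxidation level.
2. Key disconnection C27–C28: ring A ⇒ iodomethyl heptacos-26-enoate (7). In the forward direction an intramolecular NiH hydroalkylation joins the terminal olefin carbon C27 to the acyloxymethyl carbon C28 and puts H on C26 in the same operation.
3. Enabling feature: C28 is a methylene bonded only to the lactone oxygen (O–C1=O) and to C27. It can therefore be carried as an ICH2–O–C(=O) unit with a weak C–I bond, an oxygen-stabilised radical and no β-hydrogen, while C26/C27 are plain ring methylenes that can be carried as a vinyl group.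
4. 7 ⇒ chloromethyl ester 6 ⇒ heptacos-26-enoic acid 5 (halide exchange; carboxylate O-alkylation).
5. C16–C17 disconnection of 5 ⇒ undec-10-enyl Grignard reagent (from 11-bromoundec-1-ene 1) + 16-bromohexadecanoic acid 2 (Cu-catalysed alkyl–alkyl coupling).

Key step: step 4

Remark: the target has no stereocentre; ring atoms are numbered from the lactone carbonyl carbon (C1) to the OCH2 carbon (C28).

**Route**

Step 1
Reactants: 1 11-bromoundec-1-ene; 2 16-bromohexadecanoic acid
Product: 5 heptacos-26-enoic acid, via undec-10-enylmagnesium bromide 3 (not isolated), via chloromagnesium 16-bromohexadecanoate 4 (not isolated)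
Conditions: 1, Mg, THF, 40 °C; separately 2, MeMgCl (1.0 equiv), THF, −20 °C; combine, Li2CuCl4 (3 mol %), THF, −20 °C → rt; then aq. HCl
Reagents that add atoms: none
Why: Kochi-type Cu-catalysed C(sp3)–C(sp3) cross-coupling of a primary alkyl Grignard reagent with a primary alkyl bromide should form the C16–C17 bond, because the acid of 2 is masked as its chloromagnesium salt 4, which is inert to the Grignard reagent at −20 °C, and the remote terminal olefin is a spectator.

Step 2
Reactants: 5 heptacos-26-enoic acid
Product: 6 chloromethyl heptacos-26-enoate
Conditions: ClCH2OSO2Cl, NaHCO3, Bu4NHSO4 (cat.), CH2Cl2/H2O, 0 °C → rt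
Reagents that add atoms: chloromethyl chlorosulfate, ClCOS(=O)(=O)Cl
Why: Phase-transfer O-alkylation of the carboxylate (SN2 at the CH2 of chloromethyl chlorosulfate, chlorosulfate as leaving group) is the standard entry to chloromethyl esters and should leave the olefin untouched under the mild biphasic basic conditions.

Step 3
Reactants: 6 chloromethyl heptacos-26-enoate
Product: 7 iodomethyl heptacos-26-enoate
Conditions: NaI, acetone, rt, dark; filtered, concentrated and used directly
Reagents that add atoms: sodium iodide, [Na+].[I-]
Why: Finkelstein halide exchange should be fast at the SN2-activated acyloxymethyl carbon and is driven by precipitation of NaCl from acetone.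

Step 4
Reactants: 7 iodomethyl heptacos-26-enoate
Product: 8 octacosanolide
Conditions: NiBr2·glyme (20 mol %), 4,4'-di-tert-butyl-2,2'-bipyridine (24 mol %), (EtO)2MeSiH (2.5 equiv), Na2CO3, DMA/THF, rt, syringe-pump addition of 7 (final 2 mM)
Reagents that add atoms: none
Why: Proposed new method: a macrocyclising intramolecular NiH hydroalkylation, in which the ligated nickel hydride (from NiBr2·glyme, the silane and Na2CO3) adds anti-Markovnikov to the terminal C26=C27 olefin to place nickel on C27, low-valent (monovalent) nickel abstracts iodine from the ICH2–O–C(=O) terminus to give the acyloxymethyl radical at C28, the radical is captured at nickel and C(sp3)–C(sp3) reductive elimination from trivalent nickel forms C27–C28. The closest known reaction type is the intermolecular NiH-catalysed hydroalkylation of terminal olefins with primary alkyl iodides and with α-acyloxyalkyl halides, and what is new is the intramolecular closure of a large ring and the unsubstituted acyloxymethyl iodide. Ring A, the 29-membered lactone, closes in the endo mode with respect to the olefin (both olefin carbons end up in the ring), and the hydride delivered to C26 gives the saturated ring directly, so no later hydrogenation is needed. No stereocentre is created. The step needs cross-coupling over hydrodeiodination, terminal regiochemistry and ring closure over oligomerisation. The substrate secures these because the acyloxy oxygen on C28 weakens the C–I bond and stabilises the radical, C28 has no β-hydrogen to lose from nickel, only the primary alkylnickel at the chain end is coupling-competent with the non-chain-walking bipyridine ligand, the two termini react with nickel by different elementary steps, and slow addition to a strain-free 29-membered closure keeps intermolecular coupling down.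

**Compound list**
1 | 11-bromoundec-1-ene | C=CCCCCCCCCCBr | starting material
2 | 16-bromohexadecanoic acid | BrCCCCCCCCCCCCCCCC(=O)O | starting material
3 | undec-10-enylmagnesium bromide | C=CCCCCCCCCC[Mg]Br | intermediate
4 | chloromagnesium 16-bromohexadecanoate | BrCCCCCCCCCCCCCCCC(=O)O[Mg]Cl | intermediate
5 | heptacos-26-enoic acid | C=CCCCCCCCCCCCCCCCCCCCCCCCCC(=O)O | intermediate
6 | chloromethyl heptacos-26-enoate | C=CCCCCCCCCCCCCCCCCCCCCCCCCC(=O)OCCl | intermediate
7 | iodomethyl heptacos-26-enoate | C=CCCCCCCCCCCCCCCCCCCCCCCCCC(=O)OCI | intermediate
8 | octacosanolide (oxacyclononacosan-2-one) | O=C1CCCCCCCCCCCCCCCCCCCCCCCCCCCO1 | target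

**Step count**
Total steps: 4. Longest linear sequence: 4 steps (from 1 or 2 to 8).

**Steps most likely to fail**

Step 4 (Proposed new method). Intermolecular coupling may outrun ring closure and give oligomers, the C–I bond may be reduced to the methyl ester before the olefin is engaged, or the nickel hydride may isomerise the olefin. The fallback uses known chemistry, sets out from 5 and comes back at 8. Heptacos-26-enoic acid 5 would be hydroformylated with linear selectivity (Rh(acac)(CO)2, Xantphos, CO/H2, toluene, 80 °C) to 28-oxooctacosanoic acid F1, which builds the same C27–C28 bond with carbon monoxide as the one-carbon unit. Reduction with NaBH4 (EtOH, 0 °C, then acid) would give 28-hydroxyoctacosanoic acid F2. Yamaguchi macrolactonisation (2,4,6-trichlorobenzoyl chloride, Et3N, THF; then DMAP, toluene, reflux, high dilution) would then close ring A at the C1–O bond to give 8.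

Step 1. Wurtz-type homocoupling of the Grignard reagent and precipitation of the magnesium carboxylate may leave the coupling incomplete. The fallback sets out from 1 and 2 and comes back at 5. Acid 2 would be esterified (MeOH, H2SO4 cat., reflux) to methyl 16-bromohexadecanoate F3. Bromide 1 would be converted with zinc dust (I2 cat., DMA, 80 °C) into undec-10-enylzinc bromide F4. Negishi alkyl–alkyl coupling (Pd2(dba)3, tricyclopentylphosphine, N-methylimidazole, THF/NMP, 80 °C) would give methyl heptacos-26-enoate F5, and saponification (LiOH, THF/H2O, then aq. HCl) would return 5.

Step 2. Phase-transfer alkylation of the waxy, poorly soluble C27 carboxylate may be sluggish, and the chloromethyl ester may alkylate a second carboxylate to give the methylene diester. The fallback sets out from 5 and comes back at 6 and avoids any carboxylate nucleophile. Acid 5 would be converted with oxalyl chloride (cat. DMF, CH2Cl2, 0 °C → rt) into heptacos-26-enoyl chloride F6. Formal insertion of formaldehyde into the C–Cl bond (paraformaldehyde, ZnCl2 cat., CH2Cl2, rt → 40 °C) would then give chloromethyl ester 6.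

Further compounds
F1 | step 4 | 28-oxooctacosanoic acid | O=CCCCCCCCCCCCCCCCCCCCCCCCCCCC(=O)O
F2 | step 4 | 28-hydroxyoctacosanoic acid | OCCCCCCCCCCCCCCCCCCCCCCCCCCCC(=O)O
F3 | step 1 | methyl 16-bromohexadecanoate | BrCCCCCCCCCCCCCCCC(=O)OC
F4 | step 1 | undec-10-enylzinc bromide | C=CCCCCCCCCC[Zn]Br
F5 | step 1 | methyl heptacos-26-enoate | C=CCCCCCCCCCCCCCCCCCCCCCCCCC(=O)OC
F6 | step 2 | heptacos-26-enoyl chloride | C=CCCCCCCCCCCCCCCCCCCCCCCCCC(=O)Cl
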